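Take the catalyst charge of each flask and subtract the impurity charge, supposing the impurity (a catalyst poison) takes out catalyst one for one. I fold this into one number.

| setting | amber | teal | blue | flask |
|---|---|---|---|---|
| solid substrate | 0.35 M | 0.35 M | 0.35 M | 0.35 M |
| gas phase | 18 mM (held) | 18 mM (held) | 18 mM (held) | 18 mM (held) |
| free catalyst | 7 mM | 7 mM | 14 mM | 7.0 mM |
| impurity | 2.8 mM | 6.3 mM | 4.2 mM | 4.2 mM |
| remark | run made earlier | run made earlier | run made earlier |  |
| time |  |  |  | 40 h |

- amber (time / h: target / %, idle complex / %): 2.00: 0, 1; 6.00: 6, 2; 12.0: 3, 1; 15.0: 3, 0; 25.0: 8, 2; 30.0: 4, 0; 40.0: 11, 0
- teal (time / h: target / %, idle complex / %): 3.00: 0, 0; 5.00: 0, 2; 8.00: 0, 2; 12.0: 0, 0; 15.0: 0, 0; 25.0: 3, 0; 40.0: 3, 2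
- blue (time / h: target / %, idle complex / %): 8.00: 4, 0; 15.0: 3, 1; 25.0: 11, 3; 30.0: 12, 3; 40.0: 17, 5

(standard deviation of a reading: 2 percentage points)

- amounts and yields of target count idle complex too
- given per volume of solution although it is solid: solid substrate
- the earlier runs were read with a standard deviation of 2 percentage points
- at the start none of the solid substrate is in solution
- at the start none of the gas phase is in solution

1. amount of target and idle complex together at 40 h, in percent of the solid substrate charged
2. the change that raises the amount of target and idle complex together at 40 h, in percent of the solid substrate charged most ("none" if none brings more than 2 percentage points) (ash / oak / cedar / larch / none)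
3. amount of target and idle complex together at 40 h, in percent of the solid substrate charged, after ash

- ash: doubling the amount of free catalyst, all else as stated
- oak: doubling the dissolution coefficient of the solid substrate, all else as stated
- cedar: doubling the transfer coefficient of the gas phase, all else as stated
- larch: doubling the solubility of the solid substrate, all else as stated

The working share is the fraction of the charged catalyst left after the impurity has taken its part, one for one:

working share = 1 − impurity charge / catalyst charge = 0.400 in this flask

Amber has 0.600, teal 0.100 and blue 0.700. The target column already counts idle complex, so I add nothing to it. Amber holds the same catalyst charge as this flask, so I scale its last reading by the shares: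

11% × 0.400 / 0.600 = 7.33%

Is one number enough? Blue carries 2.33 times amber's working catalyst, yet its last reading is 1.55 times amber's, with a scatter of 2 percentage points. So the share orders the runs but doesn't scale them exactly, and my figure is rough. Ash turns this flask into blue, so I expect about 17% and choose ash; the other changes were never run.

The forecast gave 7.5%, ash and 22%, the last one above my figure. Like me it took ash to turn this flask into blue, but it read blue from other totals than my target column: “Smoothed totals (target plus idle complex) rise about linearly”

The flask gives 8.04%, best ash with a gain of 8.4 points, and 16.4% after ash.

    starting material + dissolved gas + free catalyst → free catalyst + target (k = 390 M⁻² h⁻¹)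
    solid substrate ⇌ starting material, rate k2*(cs2 - [starting material]) while solid is left; crystals form when [starting material] > cs2 (solubility = 0.300 M, k = 0.0130 h⁻¹)
    free catalyst + target ⇌ idle complex, settled at all times (K = 45.0 M⁻¹)
    gas phase ⇌ dissolved gas, rate k4*(csat - [dissolved gas]) (kL = 33.0 h⁻¹)
    free catalyst + impurity → spent catalyst (k = 91.0 M⁻¹ h⁻¹)

In this flask the impurity is down to 0.497% of its charge at 20.0 h, earlier than the 23.9 h by which half of the catalytic turnover to target is done. Spent catalyst then stands at 59.7%, against one minus the working share, 60.0%. A flask with 0.028 M of free catalyst has a working share of 0.850, so 15.0% should be spent, and it ends with 15.0% spent catalyst.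

(The numbers in the tables are calculated with made-up constants; the scatter is artificial.)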